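All runs come from a simulation with constants of no real substance; scatter was added.

Start late: between 8.00 min and 10.0 min, free Sub is still falling in both runs, so the flask's answer depends on how fast Sub goes, and you need a rate before you need a model.

| setting | Monday's | Tuesday's | flask |
|---|---|---|---|
| Sub | 0.067 M | 0.15 M | 0.10 M |
| Oth | 1 mM | 1 mM | 1.00 mM |
| Oth2 | 0.10 M | 0.10 M | 0.100 M |
| remark | run made earlier | run made earlier |  |
| time |  |  | 10 min |

| run | time / min | Sub / % | Tgt / % |
|---|---|---|---|
| Monday's | 2.50 | 38 | 32 |
| Monday's | 5.00 | 18 | 44 |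
| Monday's | 8.00 | 10 | 54 |
| Monday's | 10.0 | 8 | 59 |
| Tuesday's | 2.50 | 40 | 27 |
| Tuesday's | 5.00 | 23 | 45 |
| Tuesday's | 8.00 | 11 | 54 |
| Tuesday's | 10.0 | 7 | 56 |

(each reading ± 1.5 percentage points)

- Oth is the free proton; pH is minus the decimal logarithm of its molar concentration
- a reading or a percentage of Tgt counts all its forms, free or not
- what has gone from Sub into another species counts as reacted, even if it can come back
- a reading of Sub is of its free form alone

* part of the Sub that has reacted at 10 min
* pH of the solution at 10 min

How fast? Take the **late half-life** of free Sub, the time in which it halves between 5.00 min and 10.0 min, from both runs pooled: 3.45 min, a reading with their scatter.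

Does the charge shift that? Tuesday's run holds 2.24 times Monday's Sub, yet their final readings are 8% and 7%, within 1.5 percentage points of each other. So at this time the percentage of free Sub shows no dependence on the charge beyond the scatter, and I read a flask at 0.10 M, between the two charges, from both runs. My reckoning takes their mean, 7.50% free Sub, so 92.5% has reacted.

What of the pH? No run reads it, but Tuesday's run, with more Sub on the same Oth, ends at 7% free Sub against Monday's 8%, so I keep Oth at its charge of 1.00 mM, which is pH 3.

The forecast says 92.5% and pH 3, since “the percentage curves match within noise”.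

The flask gives 91.8% reacted and pH 3.00.

    Sub + Oth → Tgt2 + Oth + Tgt (k = 2.50 M⁻¹ s⁻¹)
    Tgt2 ⇌ Bse + Oth, settled at all times (K = 3.20 × 10⁻¹⁰ M)
    Sub → Tgt2 + Tgt (k = 7.80 × 10⁻⁴ s⁻¹)
    Sub + Oth2 → Sid (k = 0.0160 M⁻¹ s⁻¹)
    Sub + Tgt ⇌ Imd, settled at all times (K = 20.0 M⁻¹)

Carried from this flask's 20.8% free Sub at 5.00 min, your late half-life gives 7.62% at 10.0 min, where 8.17% stands; carried from the 40.2% of the same flask read at 2.50 min, it gives 8.90%. At 10.0 min in this flask, Sub is used 2.1 times as fast by Sub + Oth as by Sub + Oth2, and the flask holds 24.9% Sid against 58.7% Tgt, all its forms counted.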